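Two questions rank these flasks: what share of the lost substrate stands as target, and how much is lost in the time given?

the same everywhere: substrate 0.72 M; catalyst 0.72 mM
- Monday's: reagent 0.36 M; temperature 4 °C; run made earlier
- Wednesday's: reagent 0.54 M; temperature 45 °C; run made earlier
- elm: reagent 0.720 M; temperature 10 °C; time 25 h
- oak: reagent 0.720 M; temperature 35 °C; time 25 h
- cedar: reagent 0.720 M; temperature −15 °C; time 25 h
- alder: reagent 0.720 M; temperature 60 °C; time 25 h

| run | time / h | target / % | substrate / % |
|---|---|---|---|
| Monday's | 4.00 | 0 | 100.8 |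
| Monday's | 8.00 | 0.4 | 98.4 |
| Monday's | 10.0 | 0.7 | 98.1 |
| Monday's | 15.0 | 1.3 | 99.1 |
| Monday's | 20.0 | 1.5 | 97.6 |
| Monday's | 25.0 | 2.8 | 96.3 |
| Wednesday's | 0.667 | 3.7 | 93.9 |
| Wednesday's | 1.33 | 7.0 | 90.9 |
| Wednesday's | 2.00 | 10.0 | 85.3 |
| Wednesday's | 2.50 | 12.4 | 82.0 |
| Wednesday's | 4.00 | 16.1 | 75.9 |

(standard deviation of a reading: 0.5 percentage points)

- what may be going on: substrate + reagent <-> target; substrate + reagent <-> isomer of the product; target + catalyst <-> isomer of the product + catalyst; catalyst <-> dormant form

1. the best flask by amount of target, in percent of the substrate charged; "all alike" if 1.5 percentage points covers them all (elm / oak / cedar / alder / all alike)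
2. amount of target at the end, in percent of the substrate charged, elm
3. amount of target at the end, in percent of the substrate charged, oak
4. amount of target at the end, in percent of the substrate charged, cedar
5. amount of target at the end, in percent of the substrate charged, alder

The share comes first. Wednesday's last reading has 16.1% target against 24.1% substrate lost, so 66.8% is my target share S, the target standing per substrate lost (the yield on converted substrate). At 2.00 h the same run reads 68.0%, so S reads steady between these two readings.

For the loss I write the reagent balance. Target and isomer each take one substrate and one reagent, and the new charges are equal, so reagent lost equals substrate lost. The rate then goes with the square of what is left, and the fraction lost is x = θ/(θ+1), with θ = kct, where k is the constant of the total loss, c the charge and t the time.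

Wednesday's run gives k = 0.00259 M⁻¹ min⁻¹. Monday's target rate gives 5.19 × 10⁻⁵ M⁻¹ min⁻¹ for target, against 0.00173 M⁻¹ min⁻¹ on Wednesday, a factor of 33.4. I spread that factor evenly per degree and apply it to k.

Oak then has θ = 1.19, so S·x is 36.3%. Alder has θ = 10.1, so S·x is 60.8%. Elm and cedar stand colder than oak, so I rank them lower. I name alder, with one doubt: S was read over 4.00 h, and alder runs 25 h and hotter.

The forecast also names alder, with 7.5% for elm, 37% for oak, 0.5% for cedar and 55% for alder, the last lower than my alder figure, and says “Alder is probably best, though not certainly.”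

The flasks give 7.97% in elm, 31.7% in oak, 0.542% in cedar and 5.48% in alder, so the best is oak.

    substrate + reagent ⇌ target (K = 1.46 M⁻¹, k = 0.00632 M⁻¹ min⁻¹, Ea = 68.0 kJ mol⁻¹, ΔH = −42.0 kJ mol⁻¹)
    substrate + reagent ⇌ isomer of the product (K = 130 M⁻¹, k = 0.00366 M⁻¹ min⁻¹, Ea = 90.0 kJ mol⁻¹, ΔH = 10.0 kJ mol⁻¹)
    target + catalyst ⇌ isomer of the product + catalyst, rate k3*[catalyst]*[target] forward; the back reaction follows from the equilibrium constant (k = 1.81 M⁻¹ min⁻¹, Ea = 65.0 kJ mol⁻¹)
    catalyst ⇌ dormant form (K = 2.65, k = 8.44 × 10⁻⁴ min⁻¹, Ea = 123 kJ mol⁻¹, ΔH = −38.0 kJ mol⁻¹)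
    (constants at 60 °C)

In alder, substrate and reagent stand at 31.2% by 12.5 h, with target at 11.6% and isomer at 57.2%. By 25.0 h alder's target is down to 5.48% and its isomer up to 72.7%, with catalyst at 40.1% and dormant form at 59.9%. Alder's S ends at 7.01%, below Wednesday's reading. Oak's S at 25.0 h is 62.0%, but at 250 h oak holds 9.74% target and its S is 11.8%.

(The readings stem from a simulated flask for substances that don't exist, noise included.)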